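**Retrosynthetic overview**
- The strategy rests on ring B (the resorcinol ring): C2', C1' and C6' form a contiguous all-carbon triad (prenyl CH2, C2 of the benzofuran, prenyl CH2) between the C3' and C5' oxygens, while C4', the most nucleophilic carbon, keeps its hydrogen.
- Key disconnection: C2'–CH2, C6'–CH2 and C1'–C2 are cut together, leading back to the C1' iodide 2, two molecules of the protected 2-iodoethanol 4 and the benzofuran-2-ylboronate 8, joined in one palladium/norbornene (Catellani) operation.
- Each prenyl group is cut at its C=C bond (Wittig) to an arylacetaldehyde, which is the two-carbon arm delivered by 4.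
- No ring is formed in the route: ring B comes intact from 5-iodoresorcinol and the benzofuran bicycle from benzofuran-6-ol.
- Endgame: fluoride desilylation, oxidation, double isopropylidene Wittig olefination, acid removal of the three MOM ethers.

Key step: step 5

Remark: primed locants refer to ring B (C1' bears the benzofuran, C3' and C5' the oxygens), unprimed locants to the benzofuran; 5-iodoresorcinol and benzofuran-6-ol are assumed to be purchasable.

**Route**

Step 1
Reactants: 1 5-iodoresorcinol
Product: 2 1-iodo-3,5-bis(methoxymethoxy)benzene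
Conditions: MOMCl, iPr2NEt, CH2Cl2, 0 °C to rt
Reagents that add atoms: chloromethyl methyl ether (MOMCl), COCCl
Why: Both phenols are O-alkylated by the reactive alpha-chloro ether under amine base (MOM protection, Williamson type), and the aryl iodide is inert.

Step 2
Reactants: 3 2-iodoethanol
Product: 4 tert-butyl(2-iodoethoxy)dimethylsilane
Conditions: TBSCl, imidazole, CH2Cl2, 0 °C to rt
Reagents that add atoms: tert-butyldimethylsilyl chloride (TBSCl), CC(C)(C)[Si](C)(C)Cl
Why: Imidazole-promoted silylation of the primary alcohol should be much faster than N-alkylation of imidazole by the primary iodide at this temperature.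

Step 3
Reactants: 5 benzofuran-6-ol
Product: 6 6-(methoxymethoxy)benzofuran
Conditions: MOMCl, iPr2NEt, CH2Cl2, 0 °C to rt
Reagents that add atoms: chloromethyl methyl ether (MOMCl), COCCl
Why: MOM protection of the phenol by O-alkylation, which leaves the furan ring untouched.

Step 4
Reactants: 6 6-(methoxymethoxy)benzofuran
Product: 8 2-[6-(methoxymethoxy)benzofuran-2-yl]-4,4,5,5-tetramethyl-1,3,2-dioxaborolane, via 2-lithio-6-(methoxymethoxy)benzofuran 7 (not isolated)
Conditions: n-BuLi, THF, −78 °C; then iPrOBpin, −78 °C to rt; aqueous work-up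
Reagents that add atoms: 2-isopropoxy-4,4,5,5-tetramethyl-1,3,2-dioxaborolane (iPrOBpin), CC(C)OB1OC(C)(C)C(C)(C)O1
Why: Lithiation–borylation: C2–H is the most acidic proton of a benzofuran and should be removed at −78 °C before MOM-directed ortho-lithiation at C7 or C5 can compete, and the aryllithium is trapped by the borate ester.

Step 5
Reactants: 2 1-iodo-3,5-bis(methoxymethoxy)benzene; 4 tert-butyl(2-iodoethoxy)dimethylsilane (two molecules incorporated); 8 2-[6-(methoxymethoxy)benzofuran-2-yl]-4,4,5,5-tetramethyl-1,3,2-dioxaborolane
Product: 9 2-{2,6-bis[2-(tert-butyldimethylsilyloxy)ethyl]-3,5-bis(methoxymethoxy)phenyl}-6-(methoxymethoxy)benzofuran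
Conditions: Pd(OAc)2 (10 mol %), norbornene (2 equiv), K2CO3, 4 (4 equiv), DMF with about 5 equiv H2O, rt to 50 °C; 8 (1.5 equiv) added slowly by syringe pump
Reagents that add atoms: none
Why: Proposed new method: oxidative addition of the C1'–I bond of 2 to zerovalent palladium and syn insertion of norbornene give a norbornylpalladium species without a syn beta-hydrogen, which metalates C2'–H with carbonate help to a five-membered palladacycle of divalent palladium; this adds the C–I bond of 4 (tetravalent palladium) and reductive elimination makes the C2'–CH2 bond, after which the same events at C6' install the second arm. With both ortho carbons substituted, strain forces beta-carbon elimination of norbornene, and the 2,6-dialkylaryl palladium iodide left behind transmetalates with boronate 8 and reductively eliminates the C1'–C2 bond. The closest known reaction type is the Catellani ortho,ortho'-dialkylation of ortho-unsubstituted aryl iodides by primary alkyl halides with Suzuki termination to 2,6-dialkylbiaryls; not yet shown is an iodide whose two ortho C–H bonds each sit next to a meta alkoxy group, here combined with a benzofuran-2-ylboronate as terminator. No ring is closed and no stereocentre is created. The step needs site selectivity for C2' and C6' over the electronically favoured C4' and the order alkylation, alkylation, arylation: the first follows from the C1' iodide, because the norbornyl-tethered palladium reaches only the two carbons ortho to it, and the second from the fact that norbornene leaves only the doubly ortho-substituted intermediate, supported by excess 4 and slow addition of 8. The saturated primary iodide 4 cannot ionise to a pi-allyl complex as a prenyl halide would, and the small MOM oxygens next to the C–H sites may assist rather than block palladation by coordination.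

Step 6
Reactants: 9 2-{2,6-bis[2-(tert-butyldimethylsilyloxy)ethyl]-3,5-bis(methoxymethoxy)phenyl}-6-(methoxymethoxy)benzofuran
Product: 10 2-[2,6-bis(2-hydroxyethyl)-3,5-bis(methoxymethoxy)phenyl]-6-(methoxymethoxy)benzofuran
Conditions: Bu4NF, THF, 0 °C to rt
Reagents that add atoms: none
Why: Fluoride-induced desilylation frees the two primary alcohols, and the aryl MOM acetals are inert to fluoride.

Step 7
Reactants: 10 2-[2,6-bis(2-hydroxyethyl)-3,5-bis(methoxymethoxy)phenyl]-6-(methoxymethoxy)benzofuran
Product: 11 2-[3,5-bis(methoxymethoxy)-2,6-bis(2-oxoethyl)phenyl]-6-(methoxymethoxy)benzofuran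
Conditions: Dess–Martin periodinane, CH2Cl2, 0 °C to rt; product used at once without chromatography
Reagents that add atoms: none
Why: Dess–Martin oxidation takes both primary alcohols to aldehydes under non-basic, non-aqueous conditions, which should avoid over-oxidation and base-induced aldol reaction of the enolisable arylacetaldehydes.

Step 8
Reactants: 11 2-[3,5-bis(methoxymethoxy)-2,6-bis(2-oxoethyl)phenyl]-6-(methoxymethoxy)benzofuran; 12 isopropyltriphenylphosphonium iodide
Product: 14 2-[3,5-bis(methoxymethoxy)-2,6-bis(3-methylbut-2-en-1-yl)phenyl]-6-(methoxymethoxy)benzofuran, via isopropylidenetriphenylphosphorane 13 (not isolated)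
Conditions: 12 (excess), n-BuLi, THF, 0 °C; then 11, −78 °C to rt
Reagents that add atoms: none
Why: Double Wittig olefination with the non-stabilised isopropylidene ylide builds both prenyl groups; the new double bonds carry two identical methyl groups, so no alkene geometry arises, and cold addition of the aldehyde to excess ylide should favour carbonyl addition over enolisation.

Step 9
Reactants: 14 2-[3,5-bis(methoxymethoxy)-2,6-bis(3-methylbut-2-en-1-yl)phenyl]-6-(methoxymethoxy)benzofuran
Product: 15 mulberrofuran V
Conditions: aq HCl (3 M), MeOH, rt to 40 °C, stopped at full conversion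
Reagents that add atoms: none
Why: Acid-catalysed transacetalisation in methanol releases the three phenols as dimethoxymethane is formed, and at this acidity and temperature MOM cleavage is expected to outpace protonation of the prenyl alkenes.

**Compound list**
1 | 5-iodoresorcinol | Oc1cc(O)cc(I)c1 | starting material
2 | 1-iodo-3,5-bis(methoxymethoxy)benzene | COCOc1cc(I)cc(OCOC)c1 | intermediate
3 | 2-iodoethanol | OCCI | starting material
4 | tert-butyl(2-iodoethoxy)dimethylsilane | CC(C)(C)[Si](C)(C)OCCI | intermediate
5 | benzofuran-6-ol | Oc1ccc2ccoc2c1 | starting material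
6 | 6-(methoxymethoxy)benzofuran | COCOc1ccc2ccoc2c1 | intermediate
7 | 2-lithio-6-(methoxymethoxy)benzofuran | [Li]c1cc2ccc(OCOC)cc2o1 | intermediate
8 | 2-[6-(methoxymethoxy)benzofuran-2-yl]-4,4,5,5-tetramethyl-1,3,2-dioxaborolane | COCOc1ccc2cc(B3OC(C)(C)C(C)(C)O3)oc2c1 | intermediate
9 | 2-{2,6-bis[2-(tert-butyldimethylsilyloxy)ethyl]-3,5-bis(methoxymethoxy)phenyl}-6-(methoxymethoxy)benzofuran | COCOc1cc(OCOC)c(CCO[Si](C)(C)C(C)(C)C)c(-c2cc3ccc(OCOC)cc3o2)c1CCO[Si](C)(C)C(C)(C)C | intermediate
10 | 2-[2,6-bis(2-hydroxyethyl)-3,5-bis(methoxymethoxy)phenyl]-6-(methoxymethoxy)benzofuran | COCOc1cc(OCOC)c(CCO)c(-c2cc3ccc(OCOC)cc3o2)c1CCO | intermediate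
11 | 2-[3,5-bis(methoxymethoxy)-2,6-bis(2-oxoethyl)phenyl]-6-(methoxymethoxy)benzofuran | COCOc1cc(OCOC)c(CC=O)c(-c2cc3ccc(OCOC)cc3o2)c1CC=O | intermediate
12 | isopropyltriphenylphosphonium iodide | CC(C)[P+](c1ccccc1)(c1ccccc1)c1ccccc1.[I-] | starting material
13 | isopropylidenetriphenylphosphorane | CC(C)=P(c1ccccc1)(c1ccccc1)c1ccccc1 | intermediate
14 | 2-[3,5-bis(methoxymethoxy)-2,6-bis(3-methylbut-2-en-1-yl)phenyl]-6-(methoxymethoxy)benzofuran | COCOc1cc(OCOC)c(CC=C(C)C)c(-c2cc3ccc(OCOC)cc3o2)c1CC=C(C)C | intermediate
15 | mulberrofuran V | CC(C)=CCc1c(O)cc(O)c(CC=C(C)C)c1-c1cc2ccc(O)cc2o1 | target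

**Step count**
Total: 9 steps. Longest linear sequence: 7 steps (steps 3, 4, 5, 6, 7, 8, 9 from benzofuran-6-ol).

**Steps most likely to fail**

1. Step 5. Palladation of the two ortho C–H bonds next to the MOM ethers may be slow, so the arylpalladium or norbornylpalladium intermediates could couple with the boronate before both arms are in place, or stop after one alkylation; protodeboronation of 8 may add to the loss. The fallback uses known chemistry, sets out from 2 and comes back at 14, so steps 6 to 8 are not needed. Compound 2 is brominated twice with N-bromosuccinimide (2 equiv, MeCN, 0 °C to rt) at the two carbons ortho to iodine and para to a MOM ether, which should give 2,4-dibromo-3-iodo-1,5-bis(methoxymethoxy)benzene F1. Suzuki coupling with 8 at the more reactive C–I bond (Pd(PPh3)4, K2CO3, dioxane/H2O, 60 °C) should give 2-[2,6-dibromo-3,5-bis(methoxymethoxy)phenyl]-6-(methoxymethoxy)benzofuran F2. Double Stille allylation (allyltributylstannane, Pd2(dba)3, P(t-Bu)3, CsF, dioxane, 100 °C) should give 2-[2,6-diallyl-3,5-bis(methoxymethoxy)phenyl]-6-(methoxymethoxy)benzofuran F3. Cross-metathesis with 2-methyl-2-butene (second-generation Grubbs catalyst (H2IMes)(PCy3)Cl2Ru=CHPh, CH2Cl2, 40 °C) then turns both allyl groups into prenyl groups and gives 14.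

2. Step 8. The basic ylide may enolise the arylacetaldehydes instead of adding to them, leading to aldol self-condensation or incomplete double olefination. The fallback reverses the polarity of the olefination and avoids the aldehyde; it sets out from 10 and comes back at 14. Appel iodination (I2, PPh3, imidazole, CH2Cl2) should give 2-[2,6-bis(2-iodoethyl)-3,5-bis(methoxymethoxy)phenyl]-6-(methoxymethoxy)benzofuran F4. Heating with PPh3 in MeCN should give the bis(triphenylphosphonium) diiodide F5. Deprotonation with KN(SiMe3)2 (THF, −78 to 0 °C) gives the bis-ylide F6, which is condensed with excess acetone to give 14.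

3. Step 9. Protonation of the prenyl alkenes may compete with acetal cleavage, closing 2,2-dimethylchroman rings onto the neighbouring phenols or adding HCl or methanol across the alkenes. The fallback avoids a free Brønsted acid; it sets out from 14 and comes back at 15. TMSOTf and 2,2'-bipyridyl (CH2Cl2, 0 °C) should exchange each aryl MOM ether for a silyl ether and give the tris(trimethylsilyl) ether of mulberrofuran V F7. Addition of water then hydrolyses the labile aryl silyl ethers to 15.

**Further compounds**
F1 | step 5 | 2,4-dibromo-3-iodo-1,5-bis(methoxymethoxy)benzene | COCOc1cc(OCOC)c(Br)c(I)c1Br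
F2 | step 5 | 2-[2,6-dibromo-3,5-bis(methoxymethoxy)phenyl]-6-(methoxymethoxy)benzofuran | COCOc1cc(OCOC)c(Br)c(-c2cc3ccc(OCOC)cc3o2)c1Br
F3 | step 5 | 2-[2,6-diallyl-3,5-bis(methoxymethoxy)phenyl]-6-(methoxymethoxy)benzofuran | COCOc1cc(OCOC)c(CC=C)c(-c2cc3ccc(OCOC)cc3o2)c1CC=C
F4 | step 8 | 2-[2,6-bis(2-iodoethyl)-3,5-bis(methoxymethoxy)phenyl]-6-(methoxymethoxy)benzofuran | COCOc1cc(OCOC)c(CCI)c(-c2cc3ccc(OCOC)cc3o2)c1CCI
F5 | step 8 | {[2-(6-(methoxymethoxy)benzofuran-2-yl)-4,6-bis(methoxymethoxy)-1,3-phenylene]bis(ethane-2,1-diyl)}bis(triphenylphosphonium) diiodide | COCOc1cc(OCOC)c(CC[P+](c2ccccc2)(c2ccccc2)c2ccccc2)c(-c2cc3ccc(OCOC)cc3o2)c1CC[P+](c1ccccc1)(c1ccccc1)c1ccccc1.[I-].[I-]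
F6 | step 8 | bis-ylide of F5, 2-{3,5-bis(methoxymethoxy)-2,6-bis[2-(triphenylphosphoranylidene)ethyl]phenyl}-6-(methoxymethoxy)benzofuran | COCOc1cc(OCOC)c(CC=P(c2ccccc2)(c2ccccc2)c2ccccc2)c(-c2cc3ccc(OCOC)cc3o2)c1CC=P(c1ccccc1)(c1ccccc1)c1ccccc1
F7 | step 9 | tris(trimethylsilyl) ether of mulberrofuran V | CC(C)=CCc1c(O[Si](C)(C)C)cc(O[Si](C)(C)C)c(CC=C(C)C)c1-c1cc2ccc(O[Si](C)(C)C)cc2o1
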